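The maple run holds the same amounts as the birch run, 0.800 M substrate, 0.880 M reagent and 0.0640 M free catalyst, so up to 21 h I read it from birch, and the question is what the next 63.0 h do.

| flask | substrate | reagent | free catalyst | time |
|---|---|---|---|---|
| birch | 0.800 M | 0.880 M | 0.0640 M |  |
| oak | 0.480 M | 0.560 M | 0.0640 M |  |
| ash | 0.800 M | 0.880 M | 0.0320 M |  |
| maple | 0.800 M | 0.880 M | 0.0640 M | 84 h |

| birch run: time / h | birch run: [target] / M | oak run: time / h | oak run: [target] / M | ash run: time / h | ash run: [target] / M |
|---|---|---|---|---|---|
| 0.93 | 0.0221 | 0.93 | 0.0142 | 0.93 | 0.0028 |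
| 2.8 | 0.0660 | 2.8 | 0.0330 | 2.8 | 0.0014 |
| 5.4 | 0.1095 | 5.4 | 0.0577 | 5.4 | 0.0020 |
| 8.6 | 0.1623 | 8.6 | 0.0751 | 8.6 | 0 |
| 12 | 0.1939 | 12 | 0.0920 | 12 | 0.0040 |
| 16 | 0.2181 | 16 | 0.1091 | 16 | 0 |
| 21 | 0.2282 | 21 | 0.1126 | 21 | 0 |

(standard deviation of a reading: 0.002 M)

- how the opening rate goes with [free catalyst] round the charge of the birch run: the exponent of the rate at two percent of substrate gone to target
- target in the maple run at 84 h, as a share of the substrate charged

- Overall: substrate + reagent -> target, with free catalyst as catalyst.
- Constant volume, constant temperature.
- What is held in complexes is read along with the free species.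
- An order is taken over about fifteen percent of the charge, up and down.

The ash run, with half the free catalyst of birch, reads no higher than 0.0040 M, so the opening rate climbs steeply with [free catalyst].

The birch run opens at 0.0236 M h⁻¹ and ends with a net rise of 0.00202 M h⁻¹. If the gain goes with [substrate][reagent], scaled from that opening, and the target read counts as what has turned, the gain at 21 h is still 0.0125 M h⁻¹, more than the net rise. A reverse step would flatten the curve too, and these readings don't part the two, but I commit to a first-order loss. That gives 21.8 h in birch: the lifetime of the target, the amount standing divided by what it loses per hour. The oak run, by the same sum from its own opening, gives 17.3 h, though its net slope of 7.00 × 10⁻⁴ M h⁻¹ is a thin reading.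

In powers of ten, the 63.0 h after birch's last reading are 1.26 decades, which leaves 0.0127 M of that stock, so I reckon the target in maple at 84 h from the late gain. I take the target to trail its gain by one lifetime, as a first-order lag does. With the birch opening as the constant, 0.0335 L mol⁻¹ h⁻¹, and reagent standing 0.0800 M above substrate, this rate law puts [substrate] in maple at 0.267 M one lifetime before 84 h. The gain there is 0.00311 M h⁻¹, and times the lifetime that makes 8.47% of the substrate, my figure.

The forecast says 2.6 and 30.5%, holding that “little more forms after 21 h”. The flask gives 2.8 and 12.3%, which is 3.8 percentage points above my figure.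

    free catalyst + reagent ⇌ catalyst-reagent complex, settled at all times (0.9520 L mol⁻¹)
    catalyst-reagent complex + substrate → target + free catalyst (3.078 L mol⁻¹ h⁻¹)
    free catalyst + impurity → spent catalyst
    target → decomposed product (0.03888 h⁻¹)

At the start the impurity takes 0.0401 M of the 0.0640 M catalyst at once as spent catalyst, and the remaining 0.0239 M, free or as catalyst-reagent complex, turns substrate into target. Meanwhile target goes on to decomposed product, and at 84 h, which is 3.85 of my lifetimes after the start, the maple run holds 0.0984 M, less than birch read at 21 h, and at 0.0389 h⁻¹ it is losing 0.00383 M h⁻¹.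

The runs are calculated on assumed constants.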